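**Retrosynthetic overview**
1. Cut the depside ester C–O bond: ring A acid 9 (3-chloro-2-hydroxy-4-methoxy-6-propylbenzoic acid) plus ring B phenol 15 (benzyl 2,4-dihydroxy-6-propylbenzoate). The benzyl ester is removed last.
2. Both rings come from one cyclohexane-1,3-dione, 4. For ring A the chlorine is placed on the carbon between the two carbonyls before aromatization, which fixes it at C3; selective 4-O-methylation follows.
3. Ring B: brominative aromatization of 4, debromination, ester exchange from methyl to benzyl.
4. Dione 4 is made by intermolecular Michael addition of dimethyl malonate to (E)-hept-3-en-2-one, then Claisen ring closure in the same pot. This is the only ring-forming event; it is then aromatized in two different ways.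

Assumption: the target has no stereocentre, so there is no enantiomer to select. The sp3 centres of intermediates 3–6 and 10 are formed without control and are erased on aromatization.

**Step 1**
Reactants: 1 (E)-hept-3-en-2-one; 2 dimethyl malonate
Product: 4 methyl 2,4-dioxo-6-propylcyclohexane-1-carboxylate, via Michael adduct 3 (not isolated)
Conditions: NaOMe (1.1 equiv), MeOH, reflux 4 h; then cold aq HCl to pH 3
Reagents that add atoms: none
Why: Michael addition of the malonate anion to the enone joins the two fragments, and the methyl-ketone enolate then closes the ring by intramolecular Claisen condensation, driven by the stable β-diketonate; the two sp3 centres are uncontrolled and disappear later.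

**Step 2**
Reactants: 4 methyl 2,4-dioxo-6-propylcyclohexane-1-carboxylate
Product: 6 methyl 3,3-dichloro-2,4-dioxo-6-propylcyclohexane-1-carboxylate, via 3-chlorodione 5 (not isolated)
Conditions: SO2Cl2 (2.05 equiv), CH2Cl2, 0 °C to rt; evaporate, use crude
Reagents that add atoms: sulfuryl chloride, ClS(Cl)(=O)=O
Why: electrophilic α-chlorination of the enolized 1,3-dione occurs twice at C3, the most nucleophilic carbon (as with dimedone); any second chlorine that enters C1 instead leads to the same arene in step 3.

**Step 3**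
Reactants: 6 methyl 3,3-dichloro-2,4-dioxo-6-propylcyclohexane-1-carboxylate
Product: 7 methyl 3-chloro-2,4-dihydroxy-6-propylbenzoate
Conditions: HCl (4 M in dioxane, 0.2 equiv), dry DMF, 100 °C, 2 h
Reagents that add atoms: none
Why: dehydrochlorinative aromatization — HCl-mediated migration of one chlorine from C3 to a ring CH, loss of HCl and enolization give the resorcinol (the same principle converts 2,2-dichlorocyclohexane-1,3-dione into 2-chlororesorcinol), and the remaining chlorine stays at C3.

**Step 4**
Reactants: 7 methyl 3-chloro-2,4-dihydroxy-6-propylbenzoate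
Product: 8 methyl 3-chloro-2-hydroxy-4-methoxy-6-propylbenzoate
Conditions: MeI (1.1 equiv), K2CO3 (1.1 equiv), acetone, reflux
Reagents that add atoms: iodomethane, CI
Why: Williamson ether synthesis; the 2-OH is hydrogen-bonded to the ester carbonyl and flanked by two substituents, so only the free, more acidic 4-OH is methylated.

**Step 5**
Reactants: 8 methyl 3-chloro-2-hydroxy-4-methoxy-6-propylbenzoate
Product: 9 3-chloro-2-hydroxy-4-methoxy-6-propylbenzoic acid
Conditions: KOH (5 equiv), DMSO/H2O 4:1, 90 °C; then aq HCl, 0 °C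
Reagents that add atoms: potassium hydroxide, [K+].[OH-]
Why: saponification of the di-ortho-substituted ester needs poorly solvated hydroxide in aqueous DMSO; the aryl chloride and aryl methyl ether are inert, and cold acidification avoids decarboxylation.

**Step 6**
Reactants: 4 methyl 2,4-dioxo-6-propylcyclohexane-1-carboxylate
Product: 12 methyl 3,5-dibromo-2,4-dihydroxy-6-propylbenzoate, via 3-bromodione 10 (not isolated), via 3-bromoresorcylate 11 (not isolated)
Conditions: Br2 (3.05 equiv), AcOH, 20 °C, 16 h; pour into water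
Reagents that add atoms: bromine, BrBr
Why: classical bromination–dehydrobromination aromatization of a dihydroresorcylate, followed by electrophilic bromination of the last free ring position, gives one crystalline product.

**Step 7**
Reactants: 12 methyl 3,5-dibromo-2,4-dihydroxy-6-propylbenzoate
Product: 13 methyl 2,4-dihydroxy-6-propylbenzoate
Conditions: H2 (1 atm), 10% Pd/C, NaOAc (2.5 equiv), MeOH, rt
Reagents that add atoms: none
Why: catalytic hydrodehalogenation cleaves both aryl C–Br bonds while the ester and phenols are untouched.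

**Step 8**
Reactants: 13 methyl 2,4-dihydroxy-6-propylbenzoate
Product: 14 2,4-dihydroxy-6-propylbenzoic acid
Conditions: KOH (6 equiv), DMSO/H2O 4:1, 90 °C, N2; then aq HCl, 0 °C
Reagents that add atoms: potassium hydroxide, [K+].[OH-]
Why: saponification of the hindered ester as in step 5; the acid is liberated cold and dried without heat because β-resorcylic acids decarboxylate when warmed in acid.

**Step 9**
Reactants: 14 2,4-dihydroxy-6-propylbenzoic acid
Product: 15 benzyl 2,4-dihydroxy-6-propylbenzoate
Conditions: BnBr (1.05 equiv), KHCO3 (1.2 equiv), DMF, rt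
Reagents that add atoms: benzyl bromide, BrCc1ccccc1
Why: SN2 O-alkylation of the carboxylate; hydrogencarbonate is too weak to deprotonate the phenols, so only the ester forms.

**Step 10**
Reactants: 9 3-chloro-2-hydroxy-4-methoxy-6-propylbenzoic acid; 15 benzyl 2,4-dihydroxy-6-propylbenzoate
Product: 17 benzyl 4-[(3-chloro-2-hydroxy-4-methoxy-6-propylbenzoyl)oxy]-2-hydroxy-6-propylbenzoate, via mixed anhydride 16 (not isolated)
Conditions: (CF3CO)2O (4 equiv), dry toluene, rt, 3 h
Reagents that add atoms: none
Why: esterification through the mixed trifluoroacetic anhydride activates even a di-ortho-substituted acid; the chelated 2-OH groups of both partners are poor nucleophiles, so only the 4-OH of 15 is acylated.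

**Step 11**
Reactants: 17 benzyl 4-[(3-chloro-2-hydroxy-4-methoxy-6-propylbenzoyl)oxy]-2-hydroxy-6-propylbenzoate
Product: 18 3-chlorodivaricatic acid, 4-[(3-chloro-2-hydroxy-4-methoxy-6-propylbenzoyl)oxy]-2-hydroxy-6-propylbenzoic acid
Conditions: H2 (1 atm), 10% Pd/C, EtOAc, rt, stopped after 1 equiv H2
Reagents that add atoms: none
Why: hydrogenolysis of the benzyl ester under neutral, base-free conditions is much faster than cleavage of the aryl C–Cl bond and leaves the depside ester intact.

**Compound list**
1 | (E)-hept-3-en-2-one | CCC/C=C/C(C)=O | starting material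
2 | dimethyl malonate | COC(=O)CC(=O)OC | starting material
3 | dimethyl 2-(2-oxoheptan-4-yl)malonate (Michael adduct, racemic) | CCCC(CC(C)=O)C(C(=O)OC)C(=O)OC | intermediate
4 | methyl 2,4-dioxo-6-propylcyclohexane-1-carboxylate (racemic, enolized, C1/C6 configuration uncontrolled) | CCCC1CC(=O)CC(=O)C1C(=O)OC | intermediate
5 | methyl 3-chloro-2,4-dioxo-6-propylcyclohexane-1-carboxylate (stereoisomer mixture) | CCCC1CC(=O)C(Cl)C(=O)C1C(=O)OC | intermediate
6 | methyl 3,3-dichloro-2,4-dioxo-6-propylcyclohexane-1-carboxylate (racemic) | CCCC1CC(=O)C(Cl)(Cl)C(=O)C1C(=O)OC | intermediate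
7 | methyl 3-chloro-2,4-dihydroxy-6-propylbenzoate | CCCc1cc(O)c(Cl)c(O)c1C(=O)OC | intermediate
8 | methyl 3-chloro-2-hydroxy-4-methoxy-6-propylbenzoate | CCCc1cc(OC)c(Cl)c(O)c1C(=O)OC | intermediate
9 | 3-chloro-2-hydroxy-4-methoxy-6-propylbenzoic acid | CCCc1cc(OC)c(Cl)c(O)c1C(=O)O | intermediate
10 | methyl 3-bromo-2,4-dioxo-6-propylcyclohexane-1-carboxylate (stereoisomer mixture) | CCCC1CC(=O)C(Br)C(=O)C1C(=O)OC | intermediate
11 | methyl 3-bromo-2,4-dihydroxy-6-propylbenzoate | CCCc1cc(O)c(Br)c(O)c1C(=O)OC | intermediate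
12 | methyl 3,5-dibromo-2,4-dihydroxy-6-propylbenzoate | CCCc1c(Br)c(O)c(Br)c(O)c1C(=O)OC | intermediate
13 | methyl 2,4-dihydroxy-6-propylbenzoate | CCCc1cc(O)cc(O)c1C(=O)OC | intermediate
14 | 2,4-dihydroxy-6-propylbenzoic acid (divaric acid) | CCCc1cc(O)cc(O)c1C(=O)O | intermediate
15 | benzyl 2,4-dihydroxy-6-propylbenzoate | CCCc1cc(O)cc(O)c1C(=O)OCc1ccccc1 | intermediate
16 | 3-chloro-2-hydroxy-4-methoxy-6-propylbenzoic trifluoroacetic anhydride | CCCc1cc(OC)c(Cl)c(O)c1C(=O)OC(=O)C(F)(F)F | intermediate
17 | benzyl 4-[(3-chloro-2-hydroxy-4-methoxy-6-propylbenzoyl)oxy]-2-hydroxy-6-propylbenzoate | CCCc1cc(OC(=O)c2c(CCC)cc(OC)c(Cl)c2O)cc(O)c1C(=O)OCc1ccccc1 | intermediate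
18 | 3-chlorodivaricatic acid | CCCc1cc(OC(=O)c2c(CCC)cc(OC)c(Cl)c2O)cc(O)c1C(=O)O | target

**Totals**
Total steps: 11. Longest linear sequence: 7 steps (steps 1, 2, 3, 4, 5, 10, 11; the ring B branch, steps 1, 6, 7, 8, 9, 10, 11, is equally long).

**Three steps most likely to fail**

Step 3 (aromatization of dichloride 6; nucleophilic ring cleavage of the gem-dichlorodiketone or chlorine scrambling could intervene). The fallback sets out from 13 and comes back at 7. NBS (1.0 equiv, MeCN, 0 °C) brominates 13 para to the chelated 2-OH and gives methyl 5-bromo-2,4-dihydroxy-6-propylbenzoate F1. SO2Cl2 (1.05 equiv, Et2O, 0 °C) can then only enter C3 and gives methyl 5-bromo-3-chloro-2,4-dihydroxy-6-propylbenzoate F2. Hydrogenolysis over Pd/C with NaOAc in MeOH, stopped after one equivalent of H2, removes the bromine much faster than the chlorine and delivers 7.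

Step 10 (the free 2-OH of acid 9 may self-acylate or oligomerize under the anhydride activation). The fallback sets out from 8 and comes back at 18. Benzylation of 8 (BnBr, K2CO3, DMF, 60 °C) gives methyl 2-(benzyloxy)-3-chloro-4-methoxy-6-propylbenzoate F3, and saponification (KOH, DMSO/H2O, 90 °C) gives 2-(benzyloxy)-3-chloro-4-methoxy-6-propylbenzoic acid F4. With (CF3CO)2O in toluene, F4 forms 2-(benzyloxy)-3-chloro-4-methoxy-6-propylbenzoic trifluoroacetic anhydride F5, which acylates the 4-OH of 15 to give benzyl 4-{[2-(benzyloxy)-3-chloro-4-methoxy-6-propylbenzoyl]oxy}-2-hydroxy-6-propylbenzoate F6. One hydrogenolysis (H2, Pd/C, EtOAc) removes both benzyl groups and gives 18.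

Step 11 (competing hydrodechlorination on Pd/C). The fallback sets out from 14 and comes back at 18, avoiding hydrogen altogether. Allyl bromide with KHCO3 in DMF converts 14 into allyl 2,4-dihydroxy-6-propylbenzoate F7. Coupling with 9 through mixed anhydride 16 ((CF3CO)2O, toluene) gives allyl 4-[(3-chloro-2-hydroxy-4-methoxy-6-propylbenzoyl)oxy]-2-hydroxy-6-propylbenzoate F8. Deallylation with Pd(PPh3)4 (zerovalent palladium, 3 mol %) and morpholine in THF at rt, followed by cold acidic work-up, gives 18.

**Further compounds**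
F1 | step 3 | methyl 5-bromo-2,4-dihydroxy-6-propylbenzoate | CCCc1c(Br)c(O)cc(O)c1C(=O)OC
F2 | step 3 | methyl 5-bromo-3-chloro-2,4-dihydroxy-6-propylbenzoate | CCCc1c(Br)c(O)c(Cl)c(O)c1C(=O)OC
F3 | step 10 | methyl 2-(benzyloxy)-3-chloro-4-methoxy-6-propylbenzoate | CCCc1cc(OC)c(Cl)c(OCc2ccccc2)c1C(=O)OC
F4 | step 10 | 2-(benzyloxy)-3-chloro-4-methoxy-6-propylbenzoic acid | CCCc1cc(OC)c(Cl)c(OCc2ccccc2)c1C(=O)O
F5 | step 10 | 2-(benzyloxy)-3-chloro-4-methoxy-6-propylbenzoic trifluoroacetic anhydride | CCCc1cc(OC)c(Cl)c(OCc2ccccc2)c1C(=O)OC(=O)C(F)(F)F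
F6 | step 10 | benzyl 4-{[2-(benzyloxy)-3-chloro-4-methoxy-6-propylbenzoyl]oxy}-2-hydroxy-6-propylbenzoate | CCCc1cc(OC(=O)c2c(CCC)cc(OC)c(Cl)c2OCc2ccccc2)cc(O)c1C(=O)OCc1ccccc1
F7 | step 11 | allyl 2,4-dihydroxy-6-propylbenzoate | CCCc1cc(O)cc(O)c1C(=O)OCC=C
F8 | step 11 | allyl 4-[(3-chloro-2-hydroxy-4-methoxy-6-propylbenzoyl)oxy]-2-hydroxy-6-propylbenzoate | CCCc1cc(OC(=O)c2c(CCC)cc(OC)c(Cl)c2O)cc(O)c1C(=O)OCC=C
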